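**Strategy.** Everything rests on disconnecting the ring-fusion bond C4a–C8a of the cis-decalin together with C1–C2 (ring A: C4a, C5, C6(=CH2), C7, C8, C8a; ring B: C1(Me2), C2, C3(=CH2), C4, C4a, C8a). An acyclic trienal is closed by an enantioselective intramolecular Diels–Alder reaction: a Z-enal (C8a=C1, its formyl group being one future C1 methyl) adds endo to a diene (C4a=C4–C3=C2) that has tether and side chain as outside substituents and CH2SiMe3 on C3. One operation forms both rings and the three cis hydrogens at C2, C4a and C8a. Formyl-to-methyl reduction and protodesilylation finish the core; the 1,2-dioxane is closed last by peroxide displacement and iodocyclisation.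

Key step: step 10

Remark on the chemistry: the (S)-configured catalyst in step 10 is written on the basis of the accepted facial model for 2-substituted enals; if the sense of induction on this Z-enal is the opposite one, the mirror-image catalyst is used.

**Fragment A (dienophile and tether)**

Step 1
Reactants: 1 tert-butyl acetate; 2 3-chloro-2-(chloromethyl)prop-1-ene
Product: 4 tert-butyl 4-(chloromethyl)pent-4-enoate, via lithium enolate 3 (not isolated)
Conditions: LiN(i-Pr)2, THF, −78 °C; then 2 (3 equiv), DMPU, −78 → 0 °C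
Reagents that add atoms: none
Why: Enolate alkylation (SN2) at an allylic chloride; the dichloride is symmetrical, so SN2 and SN2' paths give the same product and the excess keeps the second C–Cl bond intact.

Step 2
Reactants: 4 tert-butyl 4-(chloromethyl)pent-4-enoate
Product: 5 tert-butyl 4-methylidenehept-6-ynoate
Conditions: HC≡CMgBr (1.3 equiv), CuI (10 mol %), THF, 0 → 50 °C
Reagents that add atoms: ethynylmagnesium bromide, C#C[Mg]Br
Why: Copper-catalysed coupling of an alkynyl Grignard reagent with the allylic chloride (again regiochemically degenerate) should give the skipped enyne, the hindered tert-butyl ester resisting addition.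

Step 3
Reactants: 5 tert-butyl 4-methylidenehept-6-ynoate
Product: 6 4-methylidenehept-6-ynal
Conditions: i-Bu2AlH (1.1 equiv), CH2Cl2, −78 °C; aq. potassium sodium tartrate
Reagents that add atoms: none
Why: Partial ester reduction: the tetrahedral aluminium hemiacetal is stable at −78 °C and releases the aldehyde only on work-up.

Step 4
Reactants: 6 4-methylidenehept-6-ynal
Product: 7 ethyl (2Z)-2-methyl-6-methylidenenon-2-en-8-ynoate
Conditions: ethyl 2-[bis(2,2,2-trifluoroethoxy)phosphoryl]propanoate, KN(SiMe3)2, 18-crown-6, THF, −78 °C; then 6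
Reagents that add atoms: ethyl 2-[bis(2,2,2-trifluoroethoxy)phosphoryl]propanoate, CCOC(=O)C(C)P(=O)(OCC(F)(F)F)OCC(F)(F)F
Why: Still–Gennari olefination: the electron-poor bis(trifluoroethyl) phosphonate makes elimination from the kinetically formed adduct fast, so the Z-trisubstituted enoate (ester cis to the chain) is expected.

**Fragment B and assembly of the trienal**

Step 5
Reactants: 8 3-[(tert-butyldimethylsilyl)oxy]propanal
Product: 9 tert-butyl[(4,4-dibromobut-3-en-1-yl)oxy]dimethylsilane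
Conditions: CBr4, PPh3, CH2Cl2, 0 °C
Reagents that add atoms: carbon tetrabromide, BrC(Br)(Br)Br
Why: Ramirez dibromo-olefination (Wittig reaction of the in situ ylide Ph3P=CBr2) converts the aldehyde into the 1,1-dibromoalkene.

Step 6
Reactants: 7 ethyl (2Z)-2-methyl-6-methylidenenon-2-en-8-ynoate; 9 tert-butyl[(4,4-dibromobut-3-en-1-yl)oxy]dimethylsilane
Product: 11 ethyl (2Z,8E,10Z)-10-bromo-13-[(tert-butyldimethylsilyl)oxy]-2-methyl-6-methylidenetrideca-2,8,10-trienoate, via alkenylboronate 10 (not isolated)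
Conditions: pinacolborane, Cp2Zr(H)Cl (5 mol %), Et3N (10 mol %), neat, 40 °C; then 9, Pd(PPh3)4 (5 mol %), TlOEt, THF/H2O, 23 °C
Reagents that add atoms: none
Why: Zirconium-catalysed syn hydroboration of the terminal alkyne gives the E-alkenylboronate, and the Suzuki–Miyaura coupling then takes the C–Br bond trans to the alkyl chain (less hindered, faster oxidative addition) so that the vinyl group ends up trans to the future C2 side chain in a Z-bromodiene.

Step 7
Reactants: 11 ethyl (2Z,8E,10Z)-10-bromo-13-[(tert-butyldimethylsilyl)oxy]-2-methyl-6-methylidenetrideca-2,8,10-trienoate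
Product: 12 ethyl (2Z,8E,10Z)-13-[(tert-butyldimethylsilyl)oxy]-2-methyl-6-methylidene-10-[(trimethylsilyl)methyl]trideca-2,8,10-trienoate
Conditions: Me3SiCH2MgCl, ZnCl2, THF, 0 °C; then 11, Pd(P(t-Bu)3)2 (5 mol %), 23 °C
Reagents that add atoms: (trimethylsilylmethyl)magnesium chloride, C[Si](C)(C)C[Mg]Cl
Why: Negishi coupling of the remaining alkenyl bromide with retention; the bulky trialkylphosphine is chosen because 2-bromo-1,3-dienes are prone to stereoinversion with less hindered ligands, and the zinc reagent leaves the ester alone.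

Step 8
Reactants: 12 ethyl (2Z,8E,10Z)-13-[(tert-butyldimethylsilyl)oxy]-2-methyl-6-methylidene-10-[(trimethylsilyl)methyl]trideca-2,8,10-trienoate
Product: 13 (2Z,8E,10Z)-13-[(tert-butyldimethylsilyl)oxy]-2-methyl-6-methylidene-10-[(trimethylsilyl)methyl]trideca-2,8,10-trien-1-ol
Conditions: i-Bu2AlH (2.5 equiv), CH2Cl2, −78 → −20 °C
Reagents that add atoms: none
Why: 1,2-Reduction of the enoate by the aluminium hydride gives the Z-allylic alcohol without touching silyl ether, allylsilane or alkene geometry.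

Step 9
Reactants: 13 (2Z,8E,10Z)-13-[(tert-butyldimethylsilyl)oxy]-2-methyl-6-methylidene-10-[(trimethylsilyl)methyl]trideca-2,8,10-trien-1-ol
Product: 14 (2Z,8E,10Z)-13-[(tert-butyldimethylsilyl)oxy]-2-methyl-6-methylidene-10-[(trimethylsilyl)methyl]trideca-2,8,10-trienal
Conditions: MnO2, CH2Cl2, 23 °C
Reagents that add atoms: none
Why: MnO2 oxidises only the allylic alcohol under neutral conditions, so the Z-enal should be obtained without isomerisation.

**Key step and completion of the carbocycle**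

Step 10
Reactants: 14 (2Z,8E,10Z)-13-[(tert-butyldimethylsilyl)oxy]-2-methyl-6-methylidene-10-[(trimethylsilyl)methyl]trideca-2,8,10-trienal
Product: 15 (1S,2S,4aS,8aS)-2-{2-[(tert-butyldimethylsilyl)oxy]ethyl}-1-methyl-6-methylidene-3-[(trimethylsilyl)methyl]-1,2,4a,5,6,7,8,8a-octahydronaphthalene-1-carbaldehyde (cis-fused; H-2, H-4a and H-8a on one face, formyl on the other)
Conditions: (S)-3,3-diphenyl-1-(2-methylphenyl)tetrahydro-1H,3H-pyrrolo[1,2-c][1,3,2]oxazaborole N-protonated with HN(SO2CF3)2 (20 mol %), CH2Cl2, −78 → −40 °C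
Reagents that add atoms: none
Why: Coordination of the formyl group to the cationic boron lowers the enal LUMO and a concerted, asynchronous intramolecular [4+2] cycloaddition follows, the C8a–C4a bond (enal β-carbon to the tethered diene terminus) running ahead of C1–C2; the closest known reaction type is the oxazaborolidinium-catalysed intramolecular Diels–Alder reaction of 2-substituted trienals. Ring B closes as the six-membered cycloadduct ring (suprafacial on both partners) and ring A closes at the same time through the four-atom tether C5–C8 that spans the new C4a–C8a bond. Because the enal is Z, formyl group and tether lie on the same side of the dienophile, so the Lewis-acid-favoured endo-formyl transition state is also tether-endo and gives the cis ring fusion. The diene carries the tether and the C2 side chain as its two outside substituents, so suprafacial addition places the C2 side chain cis to C5, that is H-2 cis to both ring-fusion hydrogens; the formyl-bearing C1 is set too but becomes CMe2 in the next step. Absolute configuration comes from the catalyst, which holds the s-trans enal by B–O coordination and a formyl C–H···O contact and shields one face with an aryl group. The step needs endo over exo selectivity (Z dienophile and Lewis acid), facial selectivity (catalyst) and survival of the allylsilane (low temperature, no free protic acid).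

Step 11
Reactants: 15 (1S,2S,4aS,8aS)-2-{2-[(tert-butyldimethylsilyl)oxy]ethyl}-1-methyl-6-methylidene-3-[(trimethylsilyl)methyl]-1,2,4a,5,6,7,8,8a-octahydronaphthalene-1-carbaldehyde
Product: 17 tert-butyl{2-[(2S,4aS,8aS)-1,1-dimethyl-6-methylidene-3-[(trimethylsilyl)methyl]-1,2,4a,5,6,7,8,8a-octahydronaphthalen-2-yl]ethoxy}dimethylsilane, via tosylhydrazone 16 (not isolated)
Conditions: TsNHNH2, EtOH, 23 °C; then catecholborane, CHCl3, 0 °C; NaOAc·3H2O, 60 °C
Reagents that add atoms: none
Why: Tosylhydrazone reduction (Caglioti type): hydride addition to C=N, loss of sulfinate and then of N2 from the diazene turns CHO into CH3 under neutral conditions that spare the allylsilane, and the C1 stereocentre disappears as C1 becomes CMe2.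

Step 12
Reactants: 17 tert-butyl{2-[(2S,4aS,8aS)-1,1-dimethyl-6-methylidene-3-[(trimethylsilyl)methyl]-1,2,4a,5,6,7,8,8a-octahydronaphthalen-2-yl]ethoxy}dimethylsilane
Product: 18 tert-butyl{2-[(2R,4aS,8aS)-1,1-dimethyl-3,6-dimethylidenedecahydronaphthalen-2-yl]ethoxy}dimethylsilane
Conditions: CF3CO2H (1.5 equiv), CH2Cl2, −20 → 0 °C; NaHCO3 quench
Reagents that add atoms: none
Why: SE2' protodesilylation: the proton adds to C4 (γ to silicon, β-silyl cation stabilisation), silicon leaves and the double bond moves to the exocyclic position, the allylsilane being far more nucleophilic than the existing 6-methylidene group.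

Step 13
Reactants: 18 tert-butyl{2-[(2R,4aS,8aS)-1,1-dimethyl-3,6-dimethylidenedecahydronaphthalen-2-yl]ethoxy}dimethylsilane
Product: 19 (2R,4aS,8aS)-2-(2-bromoethyl)-1,1-dimethyl-3,6-dimethylidenedecahydronaphthalene
Conditions: Ph3PBr2, CH2Cl2, 23 °C
Reagents that add atoms: dibromotriphenylphosphorane, BrP(Br)(c1ccccc1)(c1ccccc1)c1ccccc1
Why: The bromophosphonium salt activates the silyl ether oxygen and bromide displaces it at the primary carbon (SN2), a direct silyl ether to bromide conversion without free acid.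

**Fragment C (side-chain stereocentres)**

Step 14
Reactants: 20 pent-3-yn-1-ol
Product: 22 (3E)-4-iodopent-3-en-1-ol, via alkenylzirconocene 21 (not isolated)
Conditions: Cp2Zr(H)Cl (2.5 equiv), THF, 23 → 40 °C; then I2, 0 °C
Reagents that add atoms: iodine, II
Why: Syn hydrozirconation with excess reagent equilibrates zirconium to the less hindered, methyl-bearing alkyne carbon and iodinolysis with retention gives the E-alkenyl iodide.

Step 15
Reactants: 22 (3E)-4-iodopent-3-en-1-ol
Product: 23 (3E)-4-iodopent-3-enal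
Conditions: Dess–Martin periodinane, NaHCO3, CH2Cl2, 0 °C
Reagents that add atoms: none
Why: Buffered Dess–Martin oxidation gives the β,γ-unsaturated aldehyde, which is used at once so that it cannot move into conjugation.

Step 16
Reactants: 23 (3E)-4-iodopent-3-enal; 24 (4R)-4-benzyl-3-propanoyl-1,3-oxazolidin-2-one
Product: 26 (4R)-4-benzyl-3-[(2R,3S,5E)-3-hydroxy-6-iodo-2-methylhept-5-enoyl]-1,3-oxazolidin-2-one, via boron enolate 25 (not isolated)
Conditions: n-Bu2BOTf, i-Pr2NEt, CH2Cl2, −78 → 0 °C; then 23, −78 → 0 °C; pH 7 buffer, MeOH, H2O2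
Reagents that add atoms: none
Why: Evans syn-aldol reaction: the Z-boron enolate reacts through a Zimmerman–Traxler chair on the face opposite the benzyl group of the (R)-auxiliary, which sets (2R,3S).

Step 17
Reactants: 26 (4R)-4-benzyl-3-[(2R,3S,5E)-3-hydroxy-6-iodo-2-methylhept-5-enoyl]-1,3-oxazolidin-2-one
Product: 27 (2S,3S,5E)-6-iodo-2-methylhept-5-ene-1,3-diol
Conditions: LiBH4, H2O (1 equiv), Et2O, 0 °C
Reagents that add atoms: none
Why: Hydride cleavage of the exocyclic imide carbonyl releases the auxiliary and gives the 1,3-diol without touching the stereocentres or the alkenyl iodide.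

Step 18
Reactants: 27 (2S,3S,5E)-6-iodo-2-methylhept-5-ene-1,3-diol
Product: 29 (2S,3S,5E)-1-[(tert-butyldimethylsilyl)oxy]-6-iodo-2-methylhept-5-en-3-yl methanesulfonate, via silyl ether 28 (not isolated)
Conditions: t-BuMe2SiCl, Et3N, 4-(dimethylamino)pyridine (cat.), CH2Cl2, −20 °C; then MeSO2Cl, Et3N, 0 °C
Reagents that add atoms: tert-butyldimethylsilyl chloride, C[Si](C)(Cl)C(C)(C)C; methanesulfonyl chloride, CS(=O)(=O)Cl
Why: The primary hydroxyl is silylated selectively on steric grounds and the secondary hydroxyl is then sulfonylated in the same flask with retention at carbon.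

**Fragment union and 1,2-dioxane**

Step 19
Reactants: 19 (2R,4aS,8aS)-2-(2-bromoethyl)-1,1-dimethyl-3,6-dimethylidenedecahydronaphthalene; 29 (2S,3S,5E)-1-[(tert-butyldimethylsilyl)oxy]-6-iodo-2-methylhept-5-en-3-yl methanesulfonate
Product: 31 (2S,3S,5E)-1-[(tert-butyldimethylsilyl)oxy]-8-[(2R,4aS,8aS)-1,1-dimethyl-3,6-dimethylidenedecahydronaphthalen-2-yl]-2,6-dimethyloct-5-en-3-yl methanesulfonate, via alkylzinc bromide 30 (not isolated)
Conditions: Zn dust, I2 (5 mol %), N,N-dimethylacetamide, 80 °C; then 29, PdCl2(dppf) (5 mol %, dppf = 1,1'-bis(diphenylphosphino)ferrocene), 23 °C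
Reagents that add atoms: none
Why: Zinc insertion into the primary C–Br bond and Negishi coupling with the E-alkenyl iodide (retention) join the fragments; alkylzinc halides tolerate the mesylate, the silyl ether and the alkenes.

Step 20
Reactants: 31 (2S,3S,5E)-1-[(tert-butyldimethylsilyl)oxy]-8-[(2R,4aS,8aS)-1,1-dimethyl-3,6-dimethylidenedecahydronaphthalen-2-yl]-2,6-dimethyloct-5-en-3-yl methanesulfonate
Product: 32 tert-butyl{[(2S,3R,5E)-8-[(2R,4aS,8aS)-1,1-dimethyl-3,6-dimethylidenedecahydronaphthalen-2-yl]-3-hydroperoxy-2,6-dimethyloct-5-en-1-yl]oxy}dimethylsilane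
Conditions: H2O2 (50 % aq., excess), KOH, MeOH/THF, 0 → 23 °C
Reagents that add atoms: hydrogen peroxide, OO
Why: SN2 displacement of the secondary mesylate by hydroperoxide anion, a strong α-effect nucleophile and weak base, inverts the carbinol carbon and gives the hydroperoxide anti to the neighbouring methyl group.

Step 21
Reactants: 32 tert-butyl{[(2S,3R,5E)-8-[(2R,4aS,8aS)-1,1-dimethyl-3,6-dimethylidenedecahydronaphthalen-2-yl]-3-hydroperoxy-2,6-dimethyloct-5-en-1-yl]oxy}dimethylsilane
Product: 33 the 5-iodo-1,2-dioxane: tert-butyl(dimethyl)silyl ether of (2S)-2-[6-{2-[(2R,4aS,8aS)-1,1-dimethyl-3,6-dimethylidenedecahydronaphthalen-2-yl]ethyl}-5-iodo-6-methyl-1,2-dioxan-3-yl]propan-1-ol (C3 and C6 as in the target; iodine equatorial and cis to the 6-methyl group)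
Conditions: N-iodosuccinimide, NaHCO3, CH2Cl2, −20 °C, dark
Reagents that add atoms: N-iodosuccinimide, O=C1CCC(=O)N1I
Why: Cycloperoxyiodination: iodonium formation at the trisubstituted alkene is followed by 6-endo attack of the hydroperoxide at the tertiary carbon anti to iodine through a chair with the C3 substituent equatorial, and the E geometry then places the 6-alkyl chain equatorial and the 6-methyl group axial (6S); the ring methylidene groups have no internal nucleophile and their iodonium ions revert.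

Step 22
Reactants: 33 the 5-iodo-1,2-dioxane
Product: 34 tert-butyl{(2S)-2-[(3R,6S)-6-{2-[(2R,4aS,8aS)-1,1-dimethyl-3,6-dimethylidenedecahydronaphthalen-2-yl]ethyl}-6-methyl-1,2-dioxan-3-yl]propoxy}dimethylsilane
Conditions: n-Bu3SnH, Et3B, air, toluene, 0 °C
Reagents that add atoms: none
Why: Radical chain dehalogenation: the ring-held β-peroxy radical is poorly aligned for epoxide-forming attack on the O–O bond and is trapped by the stannane at low temperature.

Step 23
Reactants: 34 tert-butyl{(2S)-2-[(3R,6S)-6-{2-[(2R,4aS,8aS)-1,1-dimethyl-3,6-dimethylidenedecahydronaphthalen-2-yl]ethyl}-6-methyl-1,2-dioxan-3-yl]propoxy}dimethylsilane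
Product: 35 (2S)-2-[(3R,6S)-6-{2-[(2R,4aS,8aS)-1,1-dimethyl-3,6-dimethylidenedecahydronaphthalen-2-yl]ethyl}-6-methyl-1,2-dioxan-3-yl]propan-1-ol
Conditions: n-Bu4NF, AcOH, THF, 0 → 23 °C
Reagents that add atoms: none
Why: Fluoride cleaves the Si–O bond, buffering with acetic acid keeping the base-sensitive CH–O–O unit intact.

Step 24
Reactants: 35 (2S)-2-[(3R,6S)-6-{2-[(2R,4aS,8aS)-1,1-dimethyl-3,6-dimethylidenedecahydronaphthalen-2-yl]ethyl}-6-methyl-1,2-dioxan-3-yl]propan-1-ol
Product: 37 (2R)-2-[(3R,6S)-6-{2-[(2R,4aS,8aS)-1,1-dimethyl-3,6-dimethylidenedecahydronaphthalen-2-yl]ethyl}-6-methyl-1,2-dioxan-3-yl]propanoic acid, via aldehyde 36 (not isolated)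
Conditions: TEMPO (2,2,6,6-tetramethylpiperidin-1-oxyl, 20 mol %), PhI(OAc)2, MeCN/pH 7 buffer, 23 °C
Reagents that add atoms: water, O
Why: Oxoammonium oxidation (TEMPO, PhI(OAc)2) takes the primary alcohol through the aldehyde and its hydrate to the acid under neutral conditions that spare the peroxide, both methylidene groups and the α-stereocentre.

**Compound list**

1 | tert-butyl acetate | CC(=O)OC(C)(C)C | starting material
2 | 3-chloro-2-(chloromethyl)prop-1-ene | C=C(CCl)CCl | starting material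
3 | lithium 1-tert-butoxyethen-1-olate | [Li]OC(=C)OC(C)(C)C | intermediate
4 | tert-butyl 4-(chloromethyl)pent-4-enoate | C=C(CCl)CCC(=O)OC(C)(C)C | intermediate
5 | tert-butyl 4-methylidenehept-6-ynoate | C#CCC(=C)CCC(=O)OC(C)(C)C | intermediate
6 | 4-methylidenehept-6-ynal | C#CCC(=C)CCC=O | intermediate
7 | ethyl (2Z)-2-methyl-6-methylidenenon-2-en-8-ynoate | CCOC(=O)/C(C)=C\CCC(=C)CC#C | intermediate
8 | 3-[(tert-butyldimethylsilyl)oxy]propanal | O=CCCO[Si](C)(C)C(C)(C)C | starting material
9 | tert-butyl[(4,4-dibromobut-3-en-1-yl)oxy]dimethylsilane | BrC(Br)=CCCO[Si](C)(C)C(C)(C)C | intermediate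
10 | ethyl (2Z,8E)-2-methyl-6-methylidene-9-(4,4,5,5-tetramethyl-1,3,2-dioxaborolan-2-yl)nona-2,8-dienoate | CCOC(=O)/C(C)=C\CCC(=C)C/C=C/B1OC(C)(C)C(C)(C)O1 | intermediate
11 | ethyl (2Z,8E,10Z)-10-bromo-13-[(tert-butyldimethylsilyl)oxy]-2-methyl-6-methylidenetrideca-2,8,10-trienoate | CCOC(=O)/C(C)=C\CCC(=C)C/C=C/C(Br)=C/CCO[Si](C)(C)C(C)(C)C | intermediate
12 | ethyl (2Z,8E,10Z)-13-[(tert-butyldimethylsilyl)oxy]-2-methyl-6-methylidene-10-[(trimethylsilyl)methyl]trideca-2,8,10-trienoate | CCOC(=O)/C(C)=C\CCC(=C)C/C=C/C(C[Si](C)(C)C)=C/CCO[Si](C)(C)C(C)(C)C | intermediate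
13 | (2Z,8E,10Z)-13-[(tert-butyldimethylsilyl)oxy]-2-methyl-6-methylidene-10-[(trimethylsilyl)methyl]trideca-2,8,10-trien-1-ol | OC/C(C)=C\CCC(=C)C/C=C/C(C[Si](C)(C)C)=C/CCO[Si](C)(C)C(C)(C)C | intermediate
14 | (2Z,8E,10Z)-13-[(tert-butyldimethylsilyl)oxy]-2-methyl-6-methylidene-10-[(trimethylsilyl)methyl]trideca-2,8,10-trienal | O=C/C(C)=C\CCC(=C)C/C=C/C(C[Si](C)(C)C)=C/CCO[Si](C)(C)C(C)(C)C | intermediate
15 | (1S,2S,4aS,8aS)-2-{2-[(tert-butyldimethylsilyl)oxy]ethyl}-1-methyl-6-methylidene-3-[(trimethylsilyl)methyl]-1,2,4a,5,6,7,8,8a-octahydronaphthalene-1-carbaldehyde | C=C1CC[C@H]2[C@@H](C1)C=C(C[Si](C)(C)C)[C@@H](CCO[Si](C)(C)C(C)(C)C)[C@@]2(C)C=O | intermediate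
16 | (E)-4-methylbenzenesulfonylhydrazone of 15 | C=C1CC[C@H]2[C@@H](C1)C=C(C[Si](C)(C)C)[C@@H](CCO[Si](C)(C)C(C)(C)C)[C@@]2(C)/C=N/NS(=O)(=O)c1ccc(C)cc1 | intermediate
17 | tert-butyl{2-[(2S,4aS,8aS)-1,1-dimethyl-6-methylidene-3-[(trimethylsilyl)methyl]-1,2,4a,5,6,7,8,8a-octahydronaphthalen-2-yl]ethoxy}dimethylsilane | C=C1CC[C@H]2[C@@H](C1)C=C(C[Si](C)(C)C)[C@@H](CCO[Si](C)(C)C(C)(C)C)C2(C)C | intermediate
18 | tert-butyl{2-[(2R,4aS,8aS)-1,1-dimethyl-3,6-dimethylidenedecahydronaphthalen-2-yl]ethoxy}dimethylsilane | C=C1CC[C@H]2[C@@H](C1)CC(=C)[C@@H](CCO[Si](C)(C)C(C)(C)C)C2(C)C | intermediate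
19 | (2R,4aS,8aS)-2-(2-bromoethyl)-1,1-dimethyl-3,6-dimethylidenedecahydronaphthalene | C=C1CC[C@H]2[C@@H](C1)CC(=C)[C@@H](CCBr)C2(C)C | intermediate
20 | pent-3-yn-1-ol | CC#CCCO | starting material
21 | (E)-alkenylzirconocene chloride of 20 with the hydroxyl as its zirconocene chloride alkoxide | C/C(=C\CCO[Zr](Cl)(C1C=CC=C1)C1C=CC=C1)[Zr](Cl)(C1C=CC=C1)C1C=CC=C1 | intermediate
22 | (3E)-4-iodopent-3-en-1-ol | C/C(I)=C\CCO | intermediate
23 | (3E)-4-iodopent-3-enal | C/C(I)=C\CC=O | intermediate
24 | (4R)-4-benzyl-3-propanoyl-1,3-oxazolidin-2-one | CCC(=O)N1[C@H](Cc2ccccc2)COC1=O | starting material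
25 | dibutylboron (Z)-enolate of 24 | C/C=C(\OB(CCCC)CCCC)N1[C@H](Cc2ccccc2)COC1=O | intermediate
26 | (4R)-4-benzyl-3-[(2R,3S,5E)-3-hydroxy-6-iodo-2-methylhept-5-enoyl]-1,3-oxazolidin-2-one | C/C(I)=C\C[C@H](O)[C@@H](C)C(=O)N1[C@H](Cc2ccccc2)COC1=O | intermediate
27 | (2S,3S,5E)-6-iodo-2-methylhept-5-ene-1,3-diol | C/C(I)=C\C[C@H](O)[C@@H](C)CO | intermediate
28 | (2S,3S,5E)-1-[(tert-butyldimethylsilyl)oxy]-6-iodo-2-methylhept-5-en-3-ol | C/C(I)=C\C[C@H](O)[C@@H](C)CO[Si](C)(C)C(C)(C)C | intermediate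
29 | (2S,3S,5E)-1-[(tert-butyldimethylsilyl)oxy]-6-iodo-2-methylhept-5-en-3-yl methanesulfonate | C/C(I)=C\C[C@H](OS(C)(=O)=O)[C@@H](C)CO[Si](C)(C)C(C)(C)C | intermediate
30 | {2-[(2R,4aS,8aS)-1,1-dimethyl-3,6-dimethylidenedecahydronaphthalen-2-yl]ethyl}zinc bromide | C=C1CC[C@H]2[C@@H](C1)CC(=C)[C@@H](CC[Zn]Br)C2(C)C | intermediate
31 | (2S,3S,5E)-1-[(tert-butyldimethylsilyl)oxy]-8-[(2R,4aS,8aS)-1,1-dimethyl-3,6-dimethylidenedecahydronaphthalen-2-yl]-2,6-dimethyloct-5-en-3-yl methanesulfonate | C=C1CC[C@H]2[C@@H](C1)CC(=C)[C@@H](CC/C(C)=C/C[C@H](OS(C)(=O)=O)[C@@H](C)CO[Si](C)(C)C(C)(C)C)C2(C)C | intermediate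
32 | tert-butyl{[(2S,3R,5E)-8-[(2R,4aS,8aS)-1,1-dimethyl-3,6-dimethylidenedecahydronaphthalen-2-yl]-3-hydroperoxy-2,6-dimethyloct-5-en-1-yl]oxy}dimethylsilane | C=C1CC[C@H]2[C@@H](C1)CC(=C)[C@@H](CC/C(C)=C/C[C@@H](OO)[C@@H](C)CO[Si](C)(C)C(C)(C)C)C2(C)C | intermediate
33 | 5-iodo-1,2-dioxane silyl ether (iodine equatorial, cis to the 6-methyl group; other centres as in 34) | C=C1CC[C@H]2[C@@H](C1)CC(=C)[C@@H](CC[C@@]1(C)[C@H](I)C[C@H]([C@@H](C)CO[Si](C)(C)C(C)(C)C)OO1)C2(C)C | intermediate
34 | tert-butyl{(2S)-2-[(3R,6S)-6-{2-[(2R,4aS,8aS)-1,1-dimethyl-3,6-dimethylidenedecahydronaphthalen-2-yl]ethyl}-6-methyl-1,2-dioxan-3-yl]propoxy}dimethylsilane | C=C1CC[C@H]2[C@@H](C1)CC(=C)[C@@H](CC[C@@]1(C)CC[C@H]([C@@H](C)CO[Si](C)(C)C(C)(C)C)OO1)C2(C)C | intermediate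
35 | (2S)-2-[(3R,6S)-6-{2-[(2R,4aS,8aS)-1,1-dimethyl-3,6-dimethylidenedecahydronaphthalen-2-yl]ethyl}-6-methyl-1,2-dioxan-3-yl]propan-1-ol | C=C1CC[C@H]2[C@@H](C1)CC(=C)[C@@H](CC[C@@]1(C)CC[C@H]([C@@H](C)CO)OO1)C2(C)C | intermediate
36 | (2R)-2-[(3R,6S)-6-{2-[(2R,4aS,8aS)-1,1-dimethyl-3,6-dimethylidenedecahydronaphthalen-2-yl]ethyl}-6-methyl-1,2-dioxan-3-yl]propanal | C=C1CC[C@H]2[C@@H](C1)CC(=C)[C@@H](CC[C@@]1(C)CC[C@H]([C@@H](C)C=O)OO1)C2(C)C | intermediate
37 | (2R)-2-[(3R,6S)-6-{2-[(2R,4aS,8aS)-1,1-dimethyl-3,6-dimethylidenedecahydronaphthalen-2-yl]ethyl}-6-methyl-1,2-dioxan-3-yl]propanoic acid | C=C1CC[C@H]2[C@@H](C1)CC(=C)[C@@H](CC[C@@]1(C)CC[C@H]([C@@H](C)C(=O)O)OO1)C2(C)C | target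

**Step count.** Total: 24 steps. Longest linear sequence: 18 steps (steps 1–4, 6–13 and 19–24).

**Steps most likely to fail**

Step 10. The acidic boron catalyst may protodesilylate the silylmethyl diene, or let the allylsilane of the product add to the activated formyl group, before the cycloadduct is secured. The fallback sets out from 11 and comes back at 15. Ester 11 is reduced with i-Bu2AlH to the bromotrienol F1 and oxidised with MnO2 to the bromotrienal F2. F2 carries no acid-labile group and is cyclised with the same catalyst to the 3-bromo-octalin aldehyde F3. Negishi coupling of F3 with Me3SiCH2ZnCl and Pd(P(t-Bu)3)2 then installs the silylmethyl group and gives 15 with no Lewis acid present.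

Step 20. Base-induced elimination of the β-branched secondary mesylate toward the allylic CH2 may outrun substitution on the large, lipophilic substrate. The fallback sets out from 28 (isolated after the silylation) and comes back at 32. Alcohol 28 is converted with (CF3SO2)2O and 2,6-lutidine at −78 °C into the triflate F4. F4 is displaced with inversion at −40 → 0 °C by the caesium salt of 2-methoxypropan-2-yl hydroperoxide (CsOH, DMF) to give the perketal F5, a masked hydroperoxide. Negishi coupling of F5 with 30 gives the coupled perketal F6, and aqueous acetic acid in THF unmasks 32.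

Step 21. The hydroperoxide may close in the 5-exo mode, or the iodonium source may be consumed at the ring methylidene groups, so that the dioxane and its quaternary centre are not formed cleanly. The fallback sets out from 32 and comes back at 34. Cycloperoxymercuration with Hg(OAc)2 in CH2Cl2 at 0 °C (strongly Markovnikov, anti) gives the 5-(acetoxymercurio)-1,2-dioxane F7. F7 is demercurated in the same flask with NaBH4 in aqueous NaOH to give 34, which also removes the separate radical dehalogenation.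

**Further compounds**

F1 | step 10 | (2Z,8E,10Z)-10-bromo-13-[(tert-butyldimethylsilyl)oxy]-2-methyl-6-methylidenetrideca-2,8,10-trien-1-ol | OC/C(C)=C\CCC(=C)C/C=C/C(Br)=C/CCO[Si](C)(C)C(C)(C)C
F2 | step 10 | (2Z,8E,10Z)-10-bromo-13-[(tert-butyldimethylsilyl)oxy]-2-methyl-6-methylidenetrideca-2,8,10-trienal | O=C/C(C)=C\CCC(=C)C/C=C/C(Br)=C/CCO[Si](C)(C)C(C)(C)C
F3 | step 10 | 3-bromo analogue of 15 (cis-fused 3-bromo-2-{2-[(tert-butyldimethylsilyl)oxy]ethyl}-1-methyl-6-methylidene-octahydronaphthalene-1-carbaldehyde with the same spatial arrangement) | C=C1CC[C@H]2[C@@H](C1)C=C(Br)[C@@H](CCO[Si](C)(C)C(C)(C)C)[C@@]2(C)C=O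
F4 | step 20 | (2S,3S,5E)-1-[(tert-butyldimethylsilyl)oxy]-6-iodo-2-methylhept-5-en-3-yl trifluoromethanesulfonate | C/C(I)=C\C[C@H](OS(=O)(=O)C(F)(F)F)[C@@H](C)CO[Si](C)(C)C(C)(C)C
F5 | step 20 | tert-butyl{[(2S,3R,5E)-6-iodo-3-[(2-methoxypropan-2-yl)peroxy]-2-methylhept-5-en-1-yl]oxy}dimethylsilane | C/C(I)=C\C[C@@H](OOC(C)(C)OC)[C@@H](C)CO[Si](C)(C)C(C)(C)C
F6 | step 20 | 2-methoxypropan-2-yl perketal of 32 | C=C1CC[C@H]2[C@@H](C1)CC(=C)[C@@H](CC/C(C)=C/C[C@@H](OOC(C)(C)OC)[C@@H](C)CO[Si](C)(C)C(C)(C)C)C2(C)C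
F7 | step 21 | 5-(acetoxymercurio) analogue of 33 | C=C1CC[C@H]2[C@@H](C1)CC(=C)[C@@H](CC[C@@]1(C)[C@H]([Hg]OC(C)=O)C[C@H]([C@@H](C)CO[Si](C)(C)C(C)(C)C)OO1)C2(C)C
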